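**Strategy**

Ring C (the pyranone) is disconnected between C2, the methylene on the ring oxygen O1, and C3, the α-carbon flanked by the C4 ketone and ring B; this β-alkoxy ketone pattern is what the key step exploits. C3 is given a temporary allyl ester, so the precursor is an acyclic α-aryl β-keto ester whose ring A oxygen carries C2 as a methylthiomethyl ether. S-Methylation turns C2 into an aryloxymethyl cation equivalent that the enol carbon captures, closing ring C and making C3 quaternary in one operation. The ester is then excised by palladium-catalysed decarboxylative asymmetric protonation, which sets the (3S) centre late.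

Key step: step 9

Remark: the target is the (3S) enantiomer (priorities C4 > C2 > aryl > H); the sense of induction in step 10 is assigned by analogy to related α-aryl chromanones, and the mirror-image ligand is used if a first run shows the opposite sense.

TIPS = triisopropylsilyl; allyl = prop-2-en-1-yl.

**Route**

Step 1
Reactants: 1 2-(2,5-dimethoxyphenyl)acetic acid
Product: 2 2-(4-bromo-2,5-dimethoxyphenyl)acetic acid
Conditions: Br2 (1.05 equiv), AcOH, rt
Reagents that add atoms: bromine, BrBr
Why: Electrophilic aromatic bromination should go to C4, which is para to the CH2CO2H group, ortho to the 5-methoxy group and less hindered than C6.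

Step 2
Reactants: 2 2-(4-bromo-2,5-dimethoxyphenyl)acetic acid
Product: 3 2-(4-hydroxy-2,5-dimethoxyphenyl)acetic acid
Conditions: Pd2(dba)3 (2 mol %), tBuXPhos (8 mol %), KOH (4 equiv), 1,4-dioxane/H2O 1:1, 100 °C; then aq HCl
Reagents that add atoms: potassium hydroxide, [K+].[OH-]
Why: Palladium-catalysed hydroxylation of an aryl bromide with hydroxide (Buchwald–Hartwig-type C–O coupling) tolerates the carboxylate, which only consumes base.

Step 3
Reactants: 3 2-(4-hydroxy-2,5-dimethoxyphenyl)acetic acid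
Product: 4 allyl 2-(4-hydroxy-2,5-dimethoxyphenyl)acetate
Conditions: allyl alcohol (10 equiv), TsOH·H2O (5 mol %), toluene, 80 °C, 4 Å MS
Reagents that add atoms: allyl alcohol, C=CCO
Why: Fischer esterification acylates the alcohol used in excess, while the phenol is a poor nucleophile under acid catalysis and stays free.

Step 4
Reactants: 4 allyl 2-(4-hydroxy-2,5-dimethoxyphenyl)acetate
Product: 5 allyl 2-[2,5-dimethoxy-4-(triisopropylsilyloxy)phenyl]acetate
Conditions: TIPSCl (1.2 equiv), imidazole (2.5 equiv), DMF, rt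
Reagents that add atoms: chlorotriisopropylsilane, CC(C)[Si](Cl)(C(C)C)C(C)C
Why: Imidazole-promoted silylation masks the ring B phenol as a base-stable, fluoride-labile ether.

Step 5
Reactants: 6 methyl 5-bromo-2,4-dihydroxybenzoate
Product: 7 methyl 2,4-dihydroxy-5-(3-methylbut-2-en-1-yl)benzoate
Conditions: tributyl(3-methylbut-2-en-1-yl)stannane (1.3 equiv), Pd(PPh3)4 (5 mol %), DMF, 100 °C
Reagents that add atoms: tributyl(3-methylbut-2-en-1-yl)stannane, CC(C)=CC[Sn](CCCC)(CCCC)CCCC
Why: Stille coupling of the aryl bromide with the allylstannane should transfer the prenyl group mainly through its unsubstituted terminus, under neutral conditions that tolerate both phenols and the ester.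

Step 6
Reactants: 7 methyl 2,4-dihydroxy-5-(3-methylbut-2-en-1-yl)benzoate
Product: 8 methyl 2-hydroxy-5-(3-methylbut-2-en-1-yl)-4-(triisopropylsilyloxy)benzoate
Conditions: TIPSCl (1.1 equiv), imidazole (2.2 equiv), CH2Cl2, 0 °C to rt
Reagents that add atoms: chlorotriisopropylsilane, CC(C)[Si](Cl)(C(C)C)C(C)C
Why: The 2-OH is held in a hydrogen bond to the ester carbonyl, so silylation should be selective for the 4-OH (the future C7 oxygen).

Step 7
Reactants: 8 methyl 2-hydroxy-5-(3-methylbut-2-en-1-yl)-4-(triisopropylsilyloxy)benzoate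
Product: 9 methyl 2-[(methylsulfanyl)methoxy]-5-(3-methylbut-2-en-1-yl)-4-(triisopropylsilyloxy)benzoate
Conditions: NaH (1.2 equiv), ClCH2SMe (1.3 equiv), NaI (10 mol %), DMF, 0 °C to rt
Reagents that add atoms: chloromethyl methyl sulfide, CSCCl
Why: Williamson alkylation of the remaining phenoxide places the future C2 on O1 as a base-stable O,S-acetal.

Step 8
Reactants: 5 allyl 2-[2,5-dimethoxy-4-(triisopropylsilyloxy)phenyl]acetate; 9 methyl 2-[(methylsulfanyl)methoxy]-5-(3-methylbut-2-en-1-yl)-4-(triisopropylsilyloxy)benzoate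
Product: 11 allyl 2-[2,5-dimethoxy-4-(triisopropylsilyloxy)phenyl]-3-{2-[(methylsulfanyl)methoxy]-5-(3-methylbut-2-en-1-yl)-4-(triisopropylsilyloxy)phenyl}-3-oxopropanoate (racemic), via lithium enolate 10 (not isolated)
Conditions: 5 (1.1 equiv), LiN(SiMe3)2 (2.2 equiv), THF, –78 °C; then 9 (1.0 equiv), –78 to 0 °C; aq NH4Cl
Reagents that add atoms: none
Why: Crossed Claisen condensation, in which the preformed ester enolate 10 is acylated on carbon by the non-enolisable benzoate and deprotonation of the product by the second equivalent of base drives the reaction.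

Step 9
Reactants: 11 allyl 2-[2,5-dimethoxy-4-(triisopropylsilyloxy)phenyl]-3-{2-[(methylsulfanyl)methoxy]-5-(3-methylbut-2-en-1-yl)-4-(triisopropylsilyloxy)phenyl}-3-oxopropanoate
Product: 13 allyl 3-[2,5-dimethoxy-4-(triisopropylsilyloxy)phenyl]-6-(3-methylbut-2-en-1-yl)-4-oxo-7-(triisopropylsilyloxy)chromane-3-carboxylate (racemic), via dimethylsulfonium triflate 12 (not isolated)
Conditions: MeOTf (1.2 equiv), 2,6-di-tert-butyl-4-methylpyridine (2 equiv), 4 Å MS, CH2Cl2, 0 °C to rt
Reagents that add atoms: methyl triflate, COS(=O)(=O)C(F)(F)F (its methyl is held by 12 and leaves as Me2S; no atom of it remains in 13)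
Why: MeOTf methylates the soft sulfur of the O,S-acetal in preference to the alkene, arenes, silyl ethers and carbonyl oxygens, and sulfonium 12 can only lose Me2S from C2, so C2 becomes an aryloxymethyl electrophile (O1=C2 oxocarbenium or its tight ion pair) next to the β-keto ester. The enol carbon C3 attacks C2 and the hindered pyridine takes the proton; this is an intramolecular Mukaiyama/Prins-type C-alkylation of a 1,3-dicarbonyl by a thiophile-activated O,S-acetal, the known way to draw oxocarbenium ions from methylthiomethyl ethers and thioglycosides. Ring C closes 6-(enolendo)-exo-tet if Me2S is displaced directly and 6-endo-trig if ionisation to the oxocarbenium comes first, both favoured. C3 becomes a quaternary stereocenter without control (racemic), which is intended because step 10 erases and resets it. The step needs C- over O-alkylation of the enol: attack through the ketone oxygen would give a six-membered enol acetal that can re-ionise on acid treatment, whereas the C2–C3 bond is irreversible, and the temporary ester favours enolisation and blocks a second alkylation at C3.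

Step 10
Reactants: 13 allyl 3-[2,5-dimethoxy-4-(triisopropylsilyloxy)phenyl]-6-(3-methylbut-2-en-1-yl)-4-oxo-7-(triisopropylsilyloxy)chromane-3-carboxylate
Product: 14 (3S)-3-[2,5-dimethoxy-4-(triisopropylsilyloxy)phenyl]-6-(3-methylbut-2-en-1-yl)-7-(triisopropylsilyloxy)chroman-4-one
Conditions: Pd2(dba)3 (5 mol %), (R)-(CF3)3-t-BuPHOX (12.5 mol %), Meldrum's acid (2.5 equiv), 1,4-dioxane, rt to 40 °C
Reagents that add atoms: none
Why: Palladium-catalysed decarboxylative asymmetric protonation, in which zerovalent palladium ionises the allyl ester, CO2 is lost and the PHOX-bound palladium enolate is protonated at C3 on one face by Meldrum's acid (which also takes up the allyl group), so that the ligand sets the (3S) centre, helped by the ortho-methoxy group of ring B.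

Step 11
Reactants: 14 (3S)-3-[2,5-dimethoxy-4-(triisopropylsilyloxy)phenyl]-6-(3-methylbut-2-en-1-yl)-7-(triisopropylsilyloxy)chroman-4-one
Product: 15 (3S)-7-hydroxy-3-(4-hydroxy-2,5-dimethoxyphenyl)-6-(3-methylbut-2-en-1-yl)chroman-4-one
Conditions: Bu4NF (2.4 equiv), AcOH (2.6 equiv), THF, 0 °C
Reagents that add atoms: none
Why: Fluoride cleaves both aryl silyl ethers, and the acetic acid buffer keeps the medium non-basic so that the enolisable C3 centre and the ortho-prenyl phenol should stay untouched.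

**Compound list**

1 | 2-(2,5-dimethoxyphenyl)acetic acid | COc1ccc(OC)c(CC(=O)O)c1 | starting material
2 | 2-(4-bromo-2,5-dimethoxyphenyl)acetic acid | COc1cc(Br)c(OC)cc1CC(=O)O | intermediate
3 | 2-(4-hydroxy-2,5-dimethoxyphenyl)acetic acid | COc1cc(O)c(OC)cc1CC(=O)O | intermediate
4 | allyl 2-(4-hydroxy-2,5-dimethoxyphenyl)acetate | C=CCOC(=O)Cc1cc(OC)c(O)cc1OC | intermediate
5 | allyl 2-[2,5-dimethoxy-4-(triisopropylsilyloxy)phenyl]acetate | C=CCOC(=O)Cc1cc(OC)c(O[Si](C(C)C)(C(C)C)C(C)C)cc1OC | intermediate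
6 | methyl 5-bromo-2,4-dihydroxybenzoate | COC(=O)c1cc(Br)c(O)cc1O | starting material
7 | methyl 2,4-dihydroxy-5-(3-methylbut-2-en-1-yl)benzoate | COC(=O)c1cc(CC=C(C)C)c(O)cc1O | intermediate
8 | methyl 2-hydroxy-5-(3-methylbut-2-en-1-yl)-4-(triisopropylsilyloxy)benzoate | COC(=O)c1cc(CC=C(C)C)c(O[Si](C(C)C)(C(C)C)C(C)C)cc1O | intermediate
9 | methyl 2-[(methylsulfanyl)methoxy]-5-(3-methylbut-2-en-1-yl)-4-(triisopropylsilyloxy)benzoate | COC(=O)c1cc(CC=C(C)C)c(O[Si](C(C)C)(C(C)C)C(C)C)cc1OCSC | intermediate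
10 | lithium enolate of 5 (not isolated) | [Li+].C=CCOC([O-])=Cc1cc(OC)c(O[Si](C(C)C)(C(C)C)C(C)C)cc1OC | intermediate
11 | allyl 2-[2,5-dimethoxy-4-(triisopropylsilyloxy)phenyl]-3-{2-[(methylsulfanyl)methoxy]-5-(3-methylbut-2-en-1-yl)-4-(triisopropylsilyloxy)phenyl}-3-oxopropanoate (racemic) | C=CCOC(=O)C(C(=O)c1cc(CC=C(C)C)c(O[Si](C(C)C)(C(C)C)C(C)C)cc1OCSC)c1cc(OC)c(O[Si](C(C)C)(C(C)C)C(C)C)cc1OC | intermediate
12 | dimethylsulfonium triflate formed from 11 by S-methylation (not isolated) | C=CCOC(=O)C(C(=O)c1cc(CC=C(C)C)c(O[Si](C(C)C)(C(C)C)C(C)C)cc1OC[S+](C)C)c1cc(OC)c(O[Si](C(C)C)(C(C)C)C(C)C)cc1OC.[O-]S(=O)(=O)C(F)(F)F | intermediate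
13 | allyl 3-[2,5-dimethoxy-4-(triisopropylsilyloxy)phenyl]-6-(3-methylbut-2-en-1-yl)-4-oxo-7-(triisopropylsilyloxy)chromane-3-carboxylate (racemic) | C=CCOC(=O)C1(c2cc(OC)c(O[Si](C(C)C)(C(C)C)C(C)C)cc2OC)COc2cc(O[Si](C(C)C)(C(C)C)C(C)C)c(CC=C(C)C)cc2C1=O | intermediate
14 | (3S)-3-[2,5-dimethoxy-4-(triisopropylsilyloxy)phenyl]-6-(3-methylbut-2-en-1-yl)-7-(triisopropylsilyloxy)chroman-4-one | COc1cc([C@H]2COc3cc(O[Si](C(C)C)(C(C)C)C(C)C)c(CC=C(C)C)cc3C2=O)c(OC)cc1O[Si](C(C)C)(C(C)C)C(C)C | intermediate
15 | (3S)-7-hydroxy-3-(4-hydroxy-2,5-dimethoxyphenyl)-6-(3-methylbut-2-en-1-yl)chroman-4-one | COc1cc([C@H]2COc3cc(O)c(CC=C(C)C)cc3C2=O)c(OC)cc1O | target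

**Count and risks**

Total step count: 11. Longest linear sequence: 8 steps (steps 1–4, then 8–11).

Steps most likely to fail:

Step 9. The enol may alkylate through oxygen instead of carbon, or the sulfonium may cyclise too slowly and be hydrolysed on work-up. The fallback tethers C2 through oxygen first and then shifts it to carbon. It sets out from 11. AgNO3 and 2,6-lutidine in THF/H2O should hydrolyse the methylthiomethyl ether to the free phenol allyl 2-[2,5-dimethoxy-4-(triisopropylsilyloxy)phenyl]-3-[2-hydroxy-5-(3-methylbut-2-en-1-yl)-4-(triisopropylsilyloxy)phenyl]-3-oxopropanoate F1. CH2BrCl and Cs2CO3 in MeCN at rt should then bridge the phenol oxygen and the ketone enolate oxygen to the cyclic enol acetal allyl 2-[2,5-dimethoxy-4-(triisopropylsilyloxy)phenyl]-2-[6-(3-methylbut-2-en-1-yl)-7-(triisopropylsilyloxy)-4H-1,3-benzodioxin-4-ylidene]acetate F2. Me2AlCl in CH2Cl2 at –78 °C should trigger a Petasis–Ferrier-type rearrangement of F2 (acetal ionisation to the aluminium enolate and the O1=C2 oxocarbenium, recombination at carbon), which closes ring C at the same C2–C3 bond and comes back to the route at 13.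

Step 10. Face selectivity of the protonation may be insufficient for an aryl group with only one ortho substituent, and the palladium enolate may be allylated instead of protonated. The fallback reduces with dynamic kinetic resolution and re-oxidises. It sets out from 13. Pd(PPh3)4 and morpholine in THF should give the racemic ketone 3-[2,5-dimethoxy-4-(triisopropylsilyloxy)phenyl]-6-(3-methylbut-2-en-1-yl)-7-(triisopropylsilyloxy)chroman-4-one F3. Transfer hydrogenation with RuCl(p-cymene)[(S,S)-TsDPEN] in HCO2H/Et3N, where C3 epimerises through the enol faster than the ketone is reduced, should give the cis alcohol (3S,4S)-3-[2,5-dimethoxy-4-(triisopropylsilyloxy)phenyl]-6-(3-methylbut-2-en-1-yl)-7-(triisopropylsilyloxy)chroman-4-ol F4. Dess–Martin periodinane with NaHCO3 in CH2Cl2 at 0 °C should oxidise F4 without touching C3 and comes back to the route at 14.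

Step 8. Conversion of the hindered, electron-rich methyl ester may be low, enolate 10 may undergo ester-enolate Claisen rearrangement on warming, and released methoxide may exchange the allyl ester. The fallback is an aldol addition at low temperature followed by oxidation. It sets out from 9. LiAlH4 in THF at 0 °C should give the benzylic alcohol {2-[(methylsulfanyl)methoxy]-5-(3-methylbut-2-en-1-yl)-4-(triisopropylsilyloxy)phenyl}methanol F5, and MnO2 in CH2Cl2 the aldehyde 2-[(methylsulfanyl)methoxy]-5-(3-methylbut-2-en-1-yl)-4-(triisopropylsilyloxy)benzaldehyde F6. Enolate 10 should add to F6 at –78 °C to give the β-hydroxy ester allyl 2-[2,5-dimethoxy-4-(triisopropylsilyloxy)phenyl]-3-hydroxy-3-{2-[(methylsulfanyl)methoxy]-5-(3-methylbut-2-en-1-yl)-4-(triisopropylsilyloxy)phenyl}propanoate F7 as a diastereomer mixture of no consequence. Dess–Martin periodinane in CH2Cl2 should oxidise F7 and comes back to the route at 11.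

**Further compounds**

F1 | step 9 | allyl 2-[2,5-dimethoxy-4-(triisopropylsilyloxy)phenyl]-3-[2-hydroxy-5-(3-methylbut-2-en-1-yl)-4-(triisopropylsilyloxy)phenyl]-3-oxopropanoate | C=CCOC(=O)C(C(=O)c1cc(CC=C(C)C)c(O[Si](C(C)C)(C(C)C)C(C)C)cc1O)c1cc(OC)c(O[Si](C(C)C)(C(C)C)C(C)C)cc1OC
F2 | step 9 | allyl 2-[2,5-dimethoxy-4-(triisopropylsilyloxy)phenyl]-2-[6-(3-methylbut-2-en-1-yl)-7-(triisopropylsilyloxy)-4H-1,3-benzodioxin-4-ylidene]acetate | C=CCOC(=O)C(c1cc(OC)c(O[Si](C(C)C)(C(C)C)C(C)C)cc1OC)=C1OCOc2cc(O[Si](C(C)C)(C(C)C)C(C)C)c(CC=C(C)C)cc21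
F3 | step 10 | racemic 3-[2,5-dimethoxy-4-(triisopropylsilyloxy)phenyl]-6-(3-methylbut-2-en-1-yl)-7-(triisopropylsilyloxy)chroman-4-one | COc1cc(C2COc3cc(O[Si](C(C)C)(C(C)C)C(C)C)c(CC=C(C)C)cc3C2=O)c(OC)cc1O[Si](C(C)C)(C(C)C)C(C)C
F4 | step 10 | (3S,4S)-3-[2,5-dimethoxy-4-(triisopropylsilyloxy)phenyl]-6-(3-methylbut-2-en-1-yl)-7-(triisopropylsilyloxy)chroman-4-ol | COc1cc([C@H]2COc3cc(O[Si](C(C)C)(C(C)C)C(C)C)c(CC=C(C)C)cc3[C@H]2O)c(OC)cc1O[Si](C(C)C)(C(C)C)C(C)C
F5 | step 8 | {2-[(methylsulfanyl)methoxy]-5-(3-methylbut-2-en-1-yl)-4-(triisopropylsilyloxy)phenyl}methanol | OCc1cc(CC=C(C)C)c(O[Si](C(C)C)(C(C)C)C(C)C)cc1OCSC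
F6 | step 8 | 2-[(methylsulfanyl)methoxy]-5-(3-methylbut-2-en-1-yl)-4-(triisopropylsilyloxy)benzaldehyde | O=Cc1cc(CC=C(C)C)c(O[Si](C(C)C)(C(C)C)C(C)C)cc1OCSC
F7 | step 8 | allyl 2-[2,5-dimethoxy-4-(triisopropylsilyloxy)phenyl]-3-hydroxy-3-{2-[(methylsulfanyl)methoxy]-5-(3-methylbut-2-en-1-yl)-4-(triisopropylsilyloxy)phenyl}propanoate | C=CCOC(=O)C(C(O)c1cc(CC=C(C)C)c(O[Si](C(C)C)(C(C)C)C(C)C)cc1OCSC)c1cc(OC)c(O[Si](C(C)C)(C(C)C)C(C)C)cc1OC
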